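## Analysis of the target

The target (19) is a bibenzyl: a fully substituted benzoic acid ring (ring A) joined through a CH2CH2 bridge to a 4-hydroxyphenyl ring (ring B). Numbered from the methoxy carbon, ring A carries C1 OCH3, C2 prenyl, C3 OH, C4 prenyl, C5 arylethyl and C6 CO2H. There is no stereocenter and no stereogenic double bond, so the whole problem is regiochemistry on a hexasubstituted arene. The sensitive groups are the two prenyl alkenes beside the C3 phenol (acid closes them to chromans, electrophiles and oxidants attack them) and the electron-rich, doubly ortho-substituted carboxylic acid, which decarboxylates in acid and, as an ordinary ester, resists saponification. The difficulty is to place six different substituents, to tell the two ring oxygens apart (C1 methylated, C3 free), and to release the hindered acid under conditions the prenyl phenol survives. The plan rests on the 1,3-relation of the oxygens at C1 and C3, with the carboxyl at C6 next to the arylethyl carbon C5. That is the pattern of a tetraketide grown from a dihydrocoumaroyl starter and folded by an aldol bond between C6 and C5 with the carboxyl retained. C2 and C4 are then the only unsubstituted ring carbons, both ortho to the C3 oxygen, so one phenol activates both for substitution.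

## Retrosynthetic reasoning

**Unmasking (19 from 18).** Only O–Si and ester C–O bonds are cut. The last step must be neither acidic nor a hydrolysis at the hindered carbonyl. The acid is therefore carried as a 2-(trimethylsilyl)ethyl ester and the ring B phenol as a triisopropylsilyl ether, so that a fluoride source releases both from 18 in one operation.

**Prenyl from allyl (18 from 17).** Each prenyl group is traced to an allyl group by exchange of the alkene terminus. Direct transfer of a prenyl unit to an arene carbon tends to give linear and branched isomers. An allyl group has no such ambiguity, and cross-metathesis corrects both termini of 17 at once.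

**Two ring C–C bonds traced to C–I bonds (17 from 16 from 15).** The C2–CH2 and C4–CH2 bonds are cut back to two aryl iodides in 16, and these to the two ring hydrogens of phenol 15. A sigmatropic relay from the C3 oxygen (O-allylation, then [3,3] shift, twice) was weighed for these bonds. Its first migration can go to either ortho carbon, so the material would run as a pair of isomers through three steps before converging. Iodination treats both ortho carbons alike, because they are the only free positions of ring A and both are activated by the C3 hydroxyl. Each intermediate is then a single compound, and both allyl groups enter in one cross-coupling.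

**Free phenol (15 from 14).** The O-allyl bond at C3 is cut. The hydroxyl must be free at the iodination stage, because only the free phenol activates both neighbours without acid, and the allyl alkene would not survive an iodinating agent.

**Methyl ether, ester and allyl ether (14 from 13, from 12, from 11).** The C1 methyl ether and the ester C–O bond are cut next, back to the acetonide-bridged lactone 12 and its phenol 11. The allyl ether protects the C3 oxygen through these steps for two reasons. With that oxygen alkylated, no para phenoxide deactivates the lactone carbonyl toward the alkoxide. The hydroxyl set free in 13 is then the only one in the molecule when it is methylated. The allyl group is chosen because it is removed under neutral conditions that leave the silyl ether, the silylethyl ester and the methyl ether untouched.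

**Ring A (11 from 9).** The key disconnection cuts the C5–C6 bond of ring A only. In 11 the C1 oxygen and the carboxyl are tied together as an acetonide and the C3 hydroxyl is free. Opening the ring gives the diketo-dioxinone 9, a masked tetraketide. The forward reaction has to fold this chain by aldol addition and aromatize it, and it delivers the two ring oxygens already differentiated.

**Chain assembly (9 from 7 and 3).** The bond between the terminal methyl carbon of keto-dioxinone 7 and the acyl carbon of amide 3 is cut. This joins the three-acetate part to the starter unit by one acylation of a dianion, with an amide that stops at the ketone stage.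

**Building blocks (7 from 4 and 5; 3 from 2 from 1).** Keto-dioxinone 7 comes from acetylation of dioxinone 4 with acetyl chloride 5. Amide 3 comes from acid 1 by amide formation (2) and silylation.

## Alternatives that were turned down

Alternative 1: aryne carbomagnesiation with carboxylation.
- Disconnection: the bond from C5 to the arylethyl chain and the C6–CO2H bond are cut together. This leads to the chloroarene 1-chloro-5-methoxy-3-(methoxymethoxy)-2,4-bis(3-methylbut-2-enyl)benzene A2 and the Grignard reagent {2-[4-(methoxymethoxy)phenyl]ethyl}magnesium bromide A4.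
- Forward key step: a hindered lithium amide removes the single ring hydrogen of A2, which lies between methoxy and chlorine. Chloride loss gives the aryne 3-methoxy-5-(methoxymethoxy)-4,6-bis(3-methylbut-2-enyl)-1,2-didehydrobenzene A3. A4 adds at the aryne carbon remote from the methoxy group, and carboxylation of the resulting arylmagnesium gives 2-methoxy-4-(methoxymethoxy)-3,5-bis(3-methylbut-2-enyl)-6-{2-[4-(methoxymethoxy)phenyl]ethyl}benzoic acid A1.
- For it: two bonds form in one flask, the methoxy group dictates the regiochemistry, and the carboxyl enters as the free acid. On that last point it is stronger than the chosen route, which needs an ester surrogate and a step to remove it. The arylethyl unit also enters late, which suits analogue work.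
- Against it: A2 already holds both prenyl groups and differentiated oxygens, so its preparation faces the same ortho-prenylation problem and saves no steps. Under the amide base the benzylic and allylic CH2 hydrogens of the prenyl groups compete with ring deprotonation. In A3 one aryne carbon sits next to a prenyl group that can undergo an intramolecular ene reaction, and that same carbon must accept a primary alkyl nucleophile. A1 still carries two methoxymethyl ethers, whose acidic removal invites chroman formation and decarboxylation.
- Comparison: the chosen route puts its risk in a room-temperature amine-mediated step with close precedent and finishes under fluoride.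

Alternative 2: Diels–Alder reaction of a bis(silyloxy)diene with an ynoate.
- Disconnection: C4–C5 and C1–C6 are cut. This gives the diene 1-methoxy-7-methyl-2-(3-methylbut-2-enyl)-1,3-bis(tert-butyldimethylsilyloxy)octa-1,3,6-triene A6 and the ynoate 2-(trimethylsilyl)ethyl 5-[4-(tert-butyldimethylsilyloxy)phenyl]pent-2-ynoate A7.
- Forward key step: [4+2] cycloaddition of A6 and A7, then loss of the methoxy group from the ketal carbon, gives 2-(trimethylsilyl)ethyl 2-hydroxy-4-(tert-butyldimethylsilyloxy)-3,5-bis(3-methylbut-2-enyl)-6-{2-[4-(tert-butyldimethylsilyloxy)phenyl]ethyl}benzoate A5.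
- For it: this is the most convergent plan. All six substituents and the oxygen differentiation arrive in the ring-forming step, and A5 is only a methylation and a fluoride treatment from the target. In step count after ring formation it is clearly stronger than the chosen route. The polarity of A6 and A7 also matches the required regiochemistry.
- Against it: A6 is substituted at both C2 and C4. The C4 substituent lowers the s-cis population and hinders the terminus that must bond to the beta carbon of A7. A7 is beta-alkylated and activated by one ester only. The heating this pairing needs is the regime in which silyl ketene acetals undergo silyl shifts and hydrolysis, and a stepwise conjugate addition can stall at an open-chain adduct. A6 also requires alpha- and gamma-prenylation of an acetoacetate and a geometry-controlled double silylation.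
- Comparison: the chosen strategy gives up this convergence for a ring formation that runs under mild base, and pays with standard steps on the finished arene.

Alternative 3: Michael–Dieckmann annulation with late aromatization.
- Disconnection: C5–C6 and C1–C2 are cut. This gives the enone (3E)-9-methyl-4-(3-methylbut-2-enyl)-1-[4-(prop-2-enyloxy)phenyl]deca-3,8-dien-5-one A9 and the malonate bis(prop-2-enyl) propanedioate A10.
- Forward key step: the anion of A10 adds to the beta carbon of A9, and Dieckmann closure of the ketone enolate onto one ester of the A10 unit follows in the same flask. The product is racemic prop-2-enyl all-trans-4-hydroxy-3,5-bis(3-methylbut-2-enyl)-2-oxo-6-{2-[4-(prop-2-enyloxy)phenyl]ethyl}cyclohex-3-ene-1-carboxylate A8.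
- For it: A9 and A10 are cheap acyclic components, the annulation is classical, and two ring bonds form with every carbon substituent in place. It needs no halogenation, cross-coupling or metathesis, and on that count it is stronger than the chosen route.
- Against it: A8 is a cyclohexane-1,3-dione and must be dehydrogenated to the resorcinol in the presence of two prenyl and two allyl alkenes, which halogenating and quinone oxidants attack. A9 is an alpha,beta-disubstituted enone and a poor acceptor for A10, and the Dieckmann step must use the enolate on the more substituted side. Three stereocenters are made only to be erased. After aromatization the two hydroxyls still have to be distinguished, and the chelated C1 hydroxyl that must be methylated is the less reactive one.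
- Comparison: the chosen route forms the ring at the aromatic oxidation level with the oxygens already told apart.

Key step: step 5

Remark: benzoate intermediates are numbered from the ester carbon, so benzoate C2, C3, C4, C5 and C6 are ring A C1, C2, C3, C4 and C5.

## Route

Step 1
Reactants: 1 3-(4-hydroxyphenyl)propanoic acid
Product: 2 3-(4-hydroxyphenyl)-N-methoxy-N-methylpropanamide
Conditions: MeNHOMe·HCl, EDC·HCl, HOBt, N-methylmorpholine, CH2Cl2, 0 °C to rt
Reagents that add atoms: N,O-dimethylhydroxylamine hydrochloride, CNOC.Cl
Why: Carbodiimide amide coupling through the hydroxybenzotriazole active ester gives the N-methoxy-N-methylamide; the amine outcompetes the phenol for the activated acid, so the phenol can stay free at this stage.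

Step 2
Reactants: 2 3-(4-hydroxyphenyl)-N-methoxy-N-methylpropanamide
Product: 3 N-methoxy-N-methyl-3-[4-(triisopropylsilyloxy)phenyl]propanamide
Conditions: iPr3SiCl, imidazole, DMF, rt
Reagents that add atoms: chlorotriisopropylsilane, CC(C)[Si](Cl)(C(C)C)C(C)C
Why: Standard silylation of a phenol with a silyl chloride and imidazole; the bulky aryl triisopropylsilyl ether should withstand lithium amide, carbonate and alkoxide bases and the cross-coupling, and it falls to fluoride in the last step together with the ester.

Step 3
Reactants: 4 2,2,6-trimethyl-1,3-dioxin-4-one; 5 acetyl chloride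
Product: 7 2,2-dimethyl-6-(2-oxopropyl)-1,3-dioxin-4-one, via lithium dienolate 6 (not isolated)
Conditions: 4 (2 equiv), LiN(SiMe3)2 (2 equiv), THF, −78 °C; then 5 (1 equiv), −78 °C; aq NH4Cl
Reagents that add atoms: none
Why: Deprotonation at the 6-methyl group gives the vinylogous ester dienolate 6, which is C-acylated at its gamma carbon by 5 (vinylogous Claisen acylation); because 7 is more acidic than 4, half of 6 is consumed as base and returns as 4 on work-up, hence the twofold amount.

Step 4
Reactants: 7 2,2-dimethyl-6-(2-oxopropyl)-1,3-dioxin-4-one; 3 N-methoxy-N-methyl-3-[4-(triisopropylsilyloxy)phenyl]propanamide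
Product: 9 6-{2,4-dioxo-6-[4-(triisopropylsilyloxy)phenyl]hexyl}-2,2-dimethyl-1,3-dioxin-4-one, via dilithium dianion 8 (not isolated)
Conditions: LiN(iPr)2 (2.2 equiv), THF, −78 °C; then 3, −78 to −20 °C; aq NH4Cl
Reagents that add atoms: none
Why: Two equivalents of amide base give dianion 8, whose terminal carbanion, formed last, is the most nucleophilic site and attacks the N-methoxy-N-methylamide 3 (Claisen-type acylation of a 1,3-dicarbonyl dianion); the chelated tetrahedral adduct persists until work-up, which prevents over-addition and proton transfer from the product. Compound 9 is labile and is taken on directly.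

Step 5
Reactants: 9 6-{2,4-dioxo-6-[4-(triisopropylsilyloxy)phenyl]hexyl}-2,2-dimethyl-1,3-dioxin-4-one
Product: 11 7-hydroxy-2,2-dimethyl-5-{2-[4-(triisopropylsilyloxy)phenyl]ethyl}-1,3-benzodioxin-4-one, via aldol adduct 10 (not isolated)
Conditions: Et3N, CH2Cl2, rt
Reagents that add atoms: none
Why: The amine removes a proton from the methylene between the dioxinone ring and the first ketone of 9; the anion is delocalized from the lactone oxygen through dioxinone C5 and C6 into the ketone enolate, and it reacts at dioxinone C5 (future ring A C6) with the distal ketone that carries the arylethyl chain (future C5), the only C–C bond formed. Adduct 10 loses its tertiary hydroxyl by E1cB elimination through the enolate of the remaining ring ketone, and tautomerization of that ketone gives the C3 phenol. The closest known reaction type is the base-mediated aldol aromatization of diketo-dioxinones to benzodioxinone resorcylates, the laboratory counterpart of polyketide folding to resorcylic acids. The single ring closes 6-exo-trig onto the ketone carbonyl; both double bonds of the ketone-derived dienolate (O–C=C–C=C) end up inside the new ring, so the closure is of the enolendo kind, while the lactone carbonyl carbon, the other end of the delocalized anion, stays outside it. No stereocenter is set: the carbinol carbon of 10 is racemic and is lost on dehydration. The selectivity needed is aldol against Claisen folding, in which the central methylene would attack the carboxyl carbon to give an acylphloroglucinol; this is shut off because that carbon is held in the dioxinone as a vinylogous carbonate, a poor acyl donor below the roughly 100 °C at which the ring fragments to an acylketene. Deprotonation at the central methylene, the most acidic site, is reversible and unproductive, because its enolate has no six-membered aldol mode open to it. The acetonide keeps the C1 oxygen and the carboxyl tied together, so the only free hydroxyl of 11 is the one at C3, between the two carbons that must later carry the prenyl groups.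

Step 6
Reactants: 11 7-hydroxy-2,2-dimethyl-5-{2-[4-(triisopropylsilyloxy)phenyl]ethyl}-1,3-benzodioxin-4-one
Product: 12 2,2-dimethyl-7-(prop-2-enyloxy)-5-{2-[4-(triisopropylsilyloxy)phenyl]ethyl}-1,3-benzodioxin-4-one
Conditions: allyl bromide, K2CO3, acetone, reflux
Reagents that add atoms: 3-bromoprop-1-ene (allyl bromide), C=CCBr
Why: Williamson etherification of the only free hydroxyl; the allyl ether masks the C3 oxygen during lactone opening and methylation and can later be removed under neutral conditions.

Step 7
Reactants: 12 2,2-dimethyl-7-(prop-2-enyloxy)-5-{2-[4-(triisopropylsilyloxy)phenyl]ethyl}-1,3-benzodioxin-4-one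
Product: 13 2-(trimethylsilyl)ethyl 2-hydroxy-4-(prop-2-enyloxy)-6-{2-[4-(triisopropylsilyloxy)phenyl]ethyl}benzoate
Conditions: Me3SiCH2CH2OH, NaH, THF, 0 °C to rt; aq NH4Cl
Reagents that add atoms: 2-(trimethylsilyl)ethanol, C[Si](C)(C)CCO
Why: Alkoxide transesterification of a salicylate acetonide: the alkoxide adds to the lactone carbonyl, the tetrahedral intermediate collapses with loss of acetone, and the chelated phenoxide that results is inert to further alkoxide. With the para oxygen alkylated the carbonyl keeps its electrophilicity, and the 2-(trimethylsilyl)ethyl ester is chosen because a doubly ortho-substituted benzoate can later be cleaved at silicon but not at the carbonyl.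

Step 8
Reactants: 13 2-(trimethylsilyl)ethyl 2-hydroxy-4-(prop-2-enyloxy)-6-{2-[4-(triisopropylsilyloxy)phenyl]ethyl}benzoate
Product: 14 2-(trimethylsilyl)ethyl 2-methoxy-4-(prop-2-enyloxy)-6-{2-[4-(triisopropylsilyloxy)phenyl]ethyl}benzoate
Conditions: MeI, K2CO3, acetone, 50 °C
Reagents that add atoms: iodomethane, CI
Why: Williamson methylation of the hydrogen-bonded salicylate hydroxyl with carbonate base; it is the only free hydroxyl and has just one ortho neighbour at this stage, which is why the methyl group is placed before C2 is substituted.

Step 9
Reactants: 14 2-(trimethylsilyl)ethyl 2-methoxy-4-(prop-2-enyloxy)-6-{2-[4-(triisopropylsilyloxy)phenyl]ethyl}benzoate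
Product: 15 2-(trimethylsilyl)ethyl 4-hydroxy-2-methoxy-6-{2-[4-(triisopropylsilyloxy)phenyl]ethyl}benzoate
Conditions: Pd(PPh3)4 (zerovalent palladium, 5 mol %), morpholine, THF, rt
Reagents that add atoms: none
Why: Tsuji–Trost-type deallylation: zerovalent palladium ionizes the allyl aryl ether to a pi-allyl complex and the phenoxide, a good leaving group para to the ester, and morpholine captures the allyl unit. The medium is neutral, so the silyl ether, the silylethyl ester and the methyl ether are untouched; the phenol is released here because the allyl alkene would not survive the iodination that follows.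

Step 10
Reactants: 15 2-(trimethylsilyl)ethyl 4-hydroxy-2-methoxy-6-{2-[4-(triisopropylsilyloxy)phenyl]ethyl}benzoate
Product: 16 2-(trimethylsilyl)ethyl 4-hydroxy-3,5-diiodo-2-methoxy-6-{2-[4-(triisopropylsilyloxy)phenyl]ethyl}benzoate
Conditions: N-iodosuccinimide (2.2 equiv), MeCN, 0 °C to rt, dark
Reagents that add atoms: N-iodosuccinimide, O=C1CCC(=O)N1I
Why: Electrophilic aromatic iodination: the two positions ortho to the free phenol are also ortho or para to the methoxy group and are the only unsubstituted carbons of ring A, so two equivalents of the reagent give one diiodide with no regiochemical choice to make. Ring B has no free hydroxyl and a bulky silyl ether, and without added acid it should not be iodinated.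

Step 11
Reactants: 16 2-(trimethylsilyl)ethyl 4-hydroxy-3,5-diiodo-2-methoxy-6-{2-[4-(triisopropylsilyloxy)phenyl]ethyl}benzoate
Product: 17 2-(trimethylsilyl)ethyl 4-hydroxy-2-methoxy-3,5-bis(prop-2-enyl)-6-{2-[4-(triisopropylsilyloxy)phenyl]ethyl}benzoate
Conditions: Bu3SnCH2CH=CH2 (3 equiv), Pd(PPh3)4 (zerovalent palladium, 10 mol %), DMF, 90 °C, argon
Reagents that add atoms: tributyl(prop-2-enyl)stannane, CCCC[Sn](CCCC)(CCCC)CC=C
Why: Twofold Stille coupling: zerovalent palladium inserts into each aryl C–I bond, the allyl group is transferred from tin, and reductive elimination forms the C2–CH2 and C4–CH2 bonds. The medium is neutral and free of fluoride, so the free phenol, the ester and both silicon groups are tolerated, and the allyl group has no linear or branched ambiguity.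

Step 12
Reactants: 17 2-(trimethylsilyl)ethyl 4-hydroxy-2-methoxy-3,5-bis(prop-2-enyl)-6-{2-[4-(triisopropylsilyloxy)phenyl]ethyl}benzoate
Product: 18 2-(trimethylsilyl)ethyl 4-hydroxy-2-methoxy-3,5-bis(3-methylbut-2-enyl)-6-{2-[4-(triisopropylsilyloxy)phenyl]ethyl}benzoate
Conditions: 2-methylbut-2-ene (large excess), RuCl2(=CHPh)(PCy3)(H2IMes) (second-generation Grubbs catalyst, 5 mol %), CH2Cl2, 40 °C
Reagents that add atoms: 2-methylbut-2-ene, CC=C(C)C
Why: Olefin cross-metathesis of the two terminal allyl groups with the trisubstituted alkene in large excess turns each into a prenyl group and releases propene; free phenols, aryl silyl ethers and esters are tolerated, and the meta-disposed allyl groups cannot close a ring with each other.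

Step 13
Reactants: 18 2-(trimethylsilyl)ethyl 4-hydroxy-2-methoxy-3,5-bis(3-methylbut-2-enyl)-6-{2-[4-(triisopropylsilyloxy)phenyl]ethyl}benzoate
Product: 19 4-hydroxy-6-[2-(4-hydroxyphenyl)ethyl]-2-methoxy-3,5-bis(3-methylbut-2-enyl)benzoic acid
Conditions: Bu4NF (4 equiv), THF, 0 °C to rt; aq NH4Cl, work-up near pH 5
Reagents that add atoms: none
Why: Fluoride cleaves the aryl silyl ether at silicon and fragments the 2-(trimethylsilyl)ethyl ester to the carboxylate, ethene and fluorotrimethylsilane, so the hindered carbonyl is never attacked. The medium stays basic to neutral and the work-up is only mildly acidic, which avoids chroman formation from the prenyl phenol and decarboxylation of the electron-rich acid.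

## Compound list

1 | 3-(4-hydroxyphenyl)propanoic acid | O=C(O)CCc1ccc(O)cc1 | starting material
2 | 3-(4-hydroxyphenyl)-N-methoxy-N-methylpropanamide | CON(C)C(=O)CCc1ccc(O)cc1 | intermediate
3 | N-methoxy-N-methyl-3-[4-(triisopropylsilyloxy)phenyl]propanamide | CON(C)C(=O)CCc1ccc(O[Si](C(C)C)(C(C)C)C(C)C)cc1 | intermediate
4 | 2,2,6-trimethyl-1,3-dioxin-4-one | CC1=CC(=O)OC(C)(C)O1 | starting material
5 | acetyl chloride | CC(=O)Cl | starting material
6 | lithium 2,2-dimethyl-6-methylidene-1,3-dioxin-4-olate (lithium dienolate of 4, not isolated) | [Li+].[O-]C1=CC(=C)OC(C)(C)O1 | intermediate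
7 | 2,2-dimethyl-6-(2-oxopropyl)-1,3-dioxin-4-one | CC(=O)CC1=CC(=O)OC(C)(C)O1 | intermediate
8 | dilithium 2,2-dimethyl-6-(2-oxidoprop-2-en-1-ylidene)-1,3-dioxin-4-olate (dianion of 7, not isolated) | [Li+].[Li+].C=C([O-])C=C1C=C([O-])OC(C)(C)O1 | intermediate
9 | 6-{2,4-dioxo-6-[4-(triisopropylsilyloxy)phenyl]hexyl}-2,2-dimethyl-1,3-dioxin-4-one | CC1(C)OC(=O)C=C(CC(=O)CC(=O)CCc2ccc(O[Si](C(C)C)(C(C)C)C(C)C)cc2)O1 | intermediate
10 | 5-hydroxy-2,2-dimethyl-5-{2-[4-(triisopropylsilyloxy)phenyl]ethyl}-5,6-dihydro-1,3-benzodioxine-4,7(8H)-dione (racemic aldol adduct, not isolated) | CC1(C)OC(=O)C2=C(CC(=O)CC2(O)CCc2ccc(O[Si](C(C)C)(C(C)C)C(C)C)cc2)O1 | intermediate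
11 | 7-hydroxy-2,2-dimethyl-5-{2-[4-(triisopropylsilyloxy)phenyl]ethyl}-1,3-benzodioxin-4-one | CC1(C)OC(=O)c2c(CCc3ccc(O[Si](C(C)C)(C(C)C)C(C)C)cc3)cc(O)cc2O1 | intermediate
12 | 2,2-dimethyl-7-(prop-2-enyloxy)-5-{2-[4-(triisopropylsilyloxy)phenyl]ethyl}-1,3-benzodioxin-4-one | CC1(C)OC(=O)c2c(CCc3ccc(O[Si](C(C)C)(C(C)C)C(C)C)cc3)cc(OCC=C)cc2O1 | intermediate
13 | 2-(trimethylsilyl)ethyl 2-hydroxy-4-(prop-2-enyloxy)-6-{2-[4-(triisopropylsilyloxy)phenyl]ethyl}benzoate | C[Si](C)(C)CCOC(=O)c1c(O)cc(OCC=C)cc1CCc1ccc(O[Si](C(C)C)(C(C)C)C(C)C)cc1 | intermediate
14 | 2-(trimethylsilyl)ethyl 2-methoxy-4-(prop-2-enyloxy)-6-{2-[4-(triisopropylsilyloxy)phenyl]ethyl}benzoate | COc1cc(OCC=C)cc(CCc2ccc(O[Si](C(C)C)(C(C)C)C(C)C)cc2)c1C(=O)OCC[Si](C)(C)C | intermediate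
15 | 2-(trimethylsilyl)ethyl 4-hydroxy-2-methoxy-6-{2-[4-(triisopropylsilyloxy)phenyl]ethyl}benzoate | COc1cc(O)cc(CCc2ccc(O[Si](C(C)C)(C(C)C)C(C)C)cc2)c1C(=O)OCC[Si](C)(C)C | intermediate
16 | 2-(trimethylsilyl)ethyl 4-hydroxy-3,5-diiodo-2-methoxy-6-{2-[4-(triisopropylsilyloxy)phenyl]ethyl}benzoate | COc1c(I)c(O)c(I)c(CCc2ccc(O[Si](C(C)C)(C(C)C)C(C)C)cc2)c1C(=O)OCC[Si](C)(C)C | intermediate
17 | 2-(trimethylsilyl)ethyl 4-hydroxy-2-methoxy-3,5-bis(prop-2-enyl)-6-{2-[4-(triisopropylsilyloxy)phenyl]ethyl}benzoate | COc1c(CC=C)c(O)c(CC=C)c(CCc2ccc(O[Si](C(C)C)(C(C)C)C(C)C)cc2)c1C(=O)OCC[Si](C)(C)C | intermediate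
18 | 2-(trimethylsilyl)ethyl 4-hydroxy-2-methoxy-3,5-bis(3-methylbut-2-enyl)-6-{2-[4-(triisopropylsilyloxy)phenyl]ethyl}benzoate | COc1c(CC=C(C)C)c(O)c(CC=C(C)C)c(CCc2ccc(O[Si](C(C)C)(C(C)C)C(C)C)cc2)c1C(=O)OCC[Si](C)(C)C | intermediate
19 | 4-hydroxy-6-[2-(4-hydroxyphenyl)ethyl]-2-methoxy-3,5-bis(3-methylbut-2-enyl)benzoic acid | COc1c(CC=C(C)C)c(O)c(CC=C(C)C)c(CCc2ccc(O)cc2)c1C(=O)O | target

## Step count and least certain steps

Total: 13 steps. Longest linear sequence: 12 steps, from 1 through steps 1, 2 and 4 to 13. The branch from 4 (step 3) joins at step 4.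

**Step 5 (key step).** The closure may stall at adduct 10 through incomplete dehydration. The enolized chain may also be diverted by oxygen attack on the dioxinone, or the labile 9 may decompose before it cyclizes. The fallback sets out from 9 and returns at 13. Compound 9 is heated in toluene at 110 °C with 2-(trimethylsilyl)ethanol. Retro-[4+2] loss of acetone gives the acylketene, which is trapped as the open-chain triketo ester 2-(trimethylsilyl)ethyl 3,5,7-trioxo-9-[4-(triisopropylsilyloxy)phenyl]nonanoate F1. Its beta-keto ester methylene, more acidic than the dioxinone position, closes onto the distal ketone under Cs2CO3 in THF followed by acetic acid, giving the resorcylate 2-(trimethylsilyl)ethyl 2,4-dihydroxy-6-{2-[4-(triisopropylsilyloxy)phenyl]ethyl}benzoate F2. Here the two oxygens are told apart by hydrogen bonding instead of by the acetonide: one equivalent of allyl bromide with K2CO3 in acetone alkylates only the non-chelated 4-hydroxyl and gives 13.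

**Step 4.** Proton transfer from the alpha-CH2 of amide 3 to the strongly basic dianion 8, or self-condensation of 7, can leave the acylation incomplete. The fallback sets out from 3 and 7 and returns at 9. Amide 3 is reduced with iBu2AlH at −78 °C to the aldehyde 3-[4-(triisopropylsilyloxy)phenyl]propanal F3. Dianion 8 adds to it in an aldol reaction, which is faster and cleaner than acylation, to give racemic 6-{4-hydroxy-2-oxo-6-[4-(triisopropylsilyloxy)phenyl]hexyl}-2,2-dimethyl-1,3-dioxin-4-one F4. Dess–Martin periodinane oxidizes the beta-hydroxy ketone to 9.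

**Step 11.** Each iodide is flanked by two substituents, so the second coupling may be slow and give way to protodeiodination. Palladium hydride species formed at 90 °C may also move the allyl double bond into conjugation with the ring. The fallback sets out from 14 and returns at 17, replacing steps 9 to 11 by a sigmatropic relay from the C3 oxygen. Heating 14 in PhNEt2 at 190 °C brings about an aromatic Claisen rearrangement. The para position carries the ester, so only ortho migration is possible, and it gives the two phenols 2-(trimethylsilyl)ethyl 4-hydroxy-2-methoxy-3-(prop-2-enyl)-6-{2-[4-(triisopropylsilyloxy)phenyl]ethyl}benzoate F5 and 2-(trimethylsilyl)ethyl 4-hydroxy-2-methoxy-5-(prop-2-enyl)-6-{2-[4-(triisopropylsilyloxy)phenyl]ethyl}benzoate F6. The pair is carried on together. Allyl bromide and K2CO3 in acetone convert them into the ethers 2-(trimethylsilyl)ethyl 2-methoxy-3-(prop-2-enyl)-4-(prop-2-enyloxy)-6-{2-[4-(triisopropylsilyloxy)phenyl]ethyl}benzoate F7 and 2-(trimethylsilyl)ethyl 2-methoxy-5-(prop-2-enyl)-4-(prop-2-enyloxy)-6-{2-[4-(triisopropylsilyloxy)phenyl]ethyl}benzoate F8. A second rearrangement at 190 °C has a single free ortho carbon in each isomer, so both converge on 17.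

**Step 7.** The excess alkoxide may attack silicon and strip the aryl silyl ether of ring B, and the phenoxide so formed would then be alkylated in step 8. The fallback sets out from 12 and returns at 13 without base. Irradiation of 12 at 300 nm in CH2Cl2 with 2-(trimethylsilyl)ethanol expels acetone and forms the transient quinoketene 6-(oxomethylidene)-3-(prop-2-enyloxy)-5-{2-[4-(triisopropylsilyloxy)phenyl]ethyl}cyclohexa-2,4-dien-1-one F9, which the alcohol traps to give 13.

## Further compounds

F1 | step 5 | 2-(trimethylsilyl)ethyl 3,5,7-trioxo-9-[4-(triisopropylsilyloxy)phenyl]nonanoate | C[Si](C)(C)CCOC(=O)CC(=O)CC(=O)CC(=O)CCc1ccc(O[Si](C(C)C)(C(C)C)C(C)C)cc1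
F2 | step 5 | 2-(trimethylsilyl)ethyl 2,4-dihydroxy-6-{2-[4-(triisopropylsilyloxy)phenyl]ethyl}benzoate | C[Si](C)(C)CCOC(=O)c1c(O)cc(O)cc1CCc1ccc(O[Si](C(C)C)(C(C)C)C(C)C)cc1
F3 | step 4 | 3-[4-(triisopropylsilyloxy)phenyl]propanal | O=CCCc1ccc(O[Si](C(C)C)(C(C)C)C(C)C)cc1
F4 | step 4 | 6-{4-hydroxy-2-oxo-6-[4-(triisopropylsilyloxy)phenyl]hexyl}-2,2-dimethyl-1,3-dioxin-4-one (racemic) | CC1(C)OC(=O)C=C(CC(=O)CC(O)CCc2ccc(O[Si](C(C)C)(C(C)C)C(C)C)cc2)O1
F5 | step 11 | 2-(trimethylsilyl)ethyl 4-hydroxy-2-methoxy-3-(prop-2-enyl)-6-{2-[4-(triisopropylsilyloxy)phenyl]ethyl}benzoate | COc1c(CC=C)c(O)cc(CCc2ccc(O[Si](C(C)C)(C(C)C)C(C)C)cc2)c1C(=O)OCC[Si](C)(C)C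
F6 | step 11 | 2-(trimethylsilyl)ethyl 4-hydroxy-2-methoxy-5-(prop-2-enyl)-6-{2-[4-(triisopropylsilyloxy)phenyl]ethyl}benzoate | COc1cc(O)c(CC=C)c(CCc2ccc(O[Si](C(C)C)(C(C)C)C(C)C)cc2)c1C(=O)OCC[Si](C)(C)C
F7 | step 11 | 2-(trimethylsilyl)ethyl 2-methoxy-3-(prop-2-enyl)-4-(prop-2-enyloxy)-6-{2-[4-(triisopropylsilyloxy)phenyl]ethyl}benzoate | COc1c(CC=C)c(OCC=C)cc(CCc2ccc(O[Si](C(C)C)(C(C)C)C(C)C)cc2)c1C(=O)OCC[Si](C)(C)C
F8 | step 11 | 2-(trimethylsilyl)ethyl 2-methoxy-5-(prop-2-enyl)-4-(prop-2-enyloxy)-6-{2-[4-(triisopropylsilyloxy)phenyl]ethyl}benzoate | COc1cc(OCC=C)c(CC=C)c(CCc2ccc(O[Si](C(C)C)(C(C)C)C(C)C)cc2)c1C(=O)OCC[Si](C)(C)C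
F9 | step 7 | 6-(oxomethylidene)-3-(prop-2-enyloxy)-5-{2-[4-(triisopropylsilyloxy)phenyl]ethyl}cyclohexa-2,4-dien-1-one | O=C=C1C(=O)C=C(OCC=C)C=C1CCc1ccc(O[Si](C(C)C)(C(C)C)C(C)C)cc1
A1 | alternative 1 | 2-methoxy-4-(methoxymethoxy)-3,5-bis(3-methylbut-2-enyl)-6-{2-[4-(methoxymethoxy)phenyl]ethyl}benzoic acid | COCOc1ccc(CCc2c(C(=O)O)c(OC)c(CC=C(C)C)c(OCOC)c2CC=C(C)C)cc1
A2 | alternative 1 | 1-chloro-5-methoxy-3-(methoxymethoxy)-2,4-bis(3-methylbut-2-enyl)benzene | COCOc1c(CC=C(C)C)c(Cl)cc(OC)c1CC=C(C)C
A3 | alternative 1 | 3-methoxy-5-(methoxymethoxy)-4,6-bis(3-methylbut-2-enyl)-1,2-didehydrobenzene | COC1=C(CC=C(C)C)C(OCOC)=C(CC=C(C)C)C#C1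
A4 | alternative 1 | {2-[4-(methoxymethoxy)phenyl]ethyl}magnesium bromide | COCOc1ccc(CC[Mg]Br)cc1
A5 | alternative 2 | 2-(trimethylsilyl)ethyl 2-hydroxy-4-(tert-butyldimethylsilyloxy)-3,5-bis(3-methylbut-2-enyl)-6-{2-[4-(tert-butyldimethylsilyloxy)phenyl]ethyl}benzoate | C[Si](C)(C)CCOC(=O)c1c(O)c(CC=C(C)C)c(O[Si](C)(C)C(C)(C)C)c(CC=C(C)C)c1CCc1ccc(O[Si](C)(C)C(C)(C)C)cc1
A6 | alternative 2 | 1-methoxy-7-methyl-2-(3-methylbut-2-enyl)-1,3-bis(tert-butyldimethylsilyloxy)octa-1,3,6-triene | COC(O[Si](C)(C)C(C)(C)C)=C(CC=C(C)C)C(O[Si](C)(C)C(C)(C)C)=CCC=C(C)C
A7 | alternative 2 | 2-(trimethylsilyl)ethyl 5-[4-(tert-butyldimethylsilyloxy)phenyl]pent-2-ynoate | C[Si](C)(C)CCOC(=O)C#CCCc1ccc(O[Si](C)(C)C(C)(C)C)cc1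
A8 | alternative 3 | prop-2-enyl all-trans-4-hydroxy-3,5-bis(3-methylbut-2-enyl)-2-oxo-6-{2-[4-(prop-2-enyloxy)phenyl]ethyl}cyclohex-3-ene-1-carboxylate (racemic, relative configuration shown) | C=CCOC(=O)[C@@H]1C(=O)C(CC=C(C)C)=C(O)[C@H](CC=C(C)C)[C@H]1CCc1ccc(OCC=C)cc1
A9 | alternative 3 | (3E)-9-methyl-4-(3-methylbut-2-enyl)-1-[4-(prop-2-enyloxy)phenyl]deca-3,8-dien-5-one | C=CCOc1ccc(CC/C=C(\CC=C(C)C)C(=O)CCC=C(C)C)cc1
A10 | alternative 3 | bis(prop-2-enyl) propanedioate | C=CCOC(=O)CC(=O)OCC=C
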